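# Total synthesis plan for CNP0584953.1 (compound 27) through a carboxylate-directed C–H/alkyne annulation

## The problem

- Compound 27 is a pseudo-dimer. A pentasubstituted benzene (ring A) and a 3-methylisoquinoline are clamped together by a 2,9-dioxabicyclo[3.3.1]nonane. An isochroman (ring B: C1, O2, C3, C4, C4a, C8a) and a 1,3-benzodioxane (ring C: C1, O, C6', C7', C3, O2) share the acetal carbon C1, the bridging oxygen O2 and the carbinol carbon C3 (isochroman numbering for rings A and B, primes for the isoquinoline).
- There are three stereocentres: 1R, 3R and 4S.
- C1 depends on C3, because the oxygen on C6' can reach C1 only across the face of ring B on which the isoquinoline stands. Only C3 and C4 have to be made.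
- C4 is independent. Its acetyl group is cis to the isoquinolinyl group, pseudo-equatorial, and wedged between H5 and the 8'-methoxy group, so there is no reason to expect it to be the more stable epimer.
- The same carbon is alpha to a ketone, benzylic, and beta to O2. The finished molecule is therefore prone to epimerisation and to retro-oxa-Michael opening in acid or base, and the ketone has to appear last and under neutral conditions.
- Other awkward features:
  - the aryl alkyl acetal para to a free phenol;
  - a formyl group in the crowded gap between OH and OMe;
  - a C3–O bond benzylic to an ortho-oxygenated arene, which invites quinone methide formation if that phenol is free while C3 still carries an acyloxy group;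
  - a basic nitrogen that binds late transition metals.
- The enabling feature lies on ring A. C8a, which carries C1, has OMe on one ortho carbon (C8) and the future ring-B carbon C4a on the other. A benzoic acid with C1 as its carboxyl carbon therefore has exactly one ortho C–H. That site is meta to both ring oxygens and is out of reach of electrophilic substitution and of alkoxy-directed lithiation.
- Ring B thus maps onto a 3-aryl-4-alkylisocoumarin, and the cis relation at C3/C4 is what syn addition of hydrogen to its C3=C4 bond delivers.

## Retrosynthesis

**27 to 26 and 25.**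
- No skeletal bond is cut. The acetyl carbonyl is exchanged for an (R)-configured carbinol (26), held as its acetate (25) while acid is in use.
- A ketal was weighed against this. It would have to be installed and removed in acid at an epimerisable centre.
- The carbinol removes the acidity of C4–H for the whole endgame, survives hydride, and can also serve as the source of absolute configuration.
- The forward reaction must be a neutral oxidation of a hindered secondary alcohol beside a hydrogen-bonded phenol.

**25 to 24.**
- The C1–O(C6') bond of ring C is cut. At the same time the formyl group goes back to a 1,3-dioxane and both phenols to methoxymethyl ethers.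
- Of the three C–O bonds around the bridge, this is the only one whose cleavage leaves C3 and C4 inside an intact six-membered ring. Cutting C3–O2 would hand the C3 configuration to a benzylic cation.
- The bicycle becomes a monocyclic 1-acetoxyisochroman, and the C1 stereocentre disappears.
- The forward step needs one acid treatment that ionises C1, frees the C6' phenol and lets it close on the only face it can reach.
- The side-chain oxygen must stay blocked, because a free hydroxyl there could capture C1 in a competing [2.2.2] dialkyl acetal.

**24 to 22.**
- C1 is taken from the acetal level back to the lactone level; no bond is cut.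
- The lactone must be reduced without ever releasing the open hydroxy aldehyde, which could re-close on the side-chain oxygen and scramble the constitution. Reduction and acylation are therefore done in one flask.
- This is also why the formyl carbon is carried as an acetal. It is brought in with the acid rather than added at the end, because ortho-formylation of the C6 phenol would have to choose the crowded C7 gap over C5, which is para to OMe.

**22 to 19.**
- The C3–H and C4–H bonds are removed. Both ring stereocentres vanish and a flat isocoumarin remains.
- Hydride conjugate addition to the ketone-level analogue was considered. It would attack a tetrasubstituted carbon and would leave an enolate beta to a carboxylate leaving group.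
- Syn hydrogenation has no such exit and gives the cis relation by mechanism.
- The forward step has to choose one face of a crowded tetrasubstituted alkene. The free allylic hydroxyl of 19 is asked to carry a cationic iridium catalyst to that face.

**19 and 18 to 6 and 17 (key disconnection).**
- The C4–C4a and O2–C3 bonds are cut, which opens ring B into benzoic acid 6 and internal alkyne 17.
- Neighbouring cuts, such as C3–C4 (aldol logic) or C1–C8a, leave the stereochemical problem untouched or need an ortho-functionalised ring A that is hard to obtain. This cut uses the single ortho C–H directly and joins two fragments of equal size.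
- An ynone partner would look more direct, but its conjugate polarity sends an aryl–metal bond to the aryl-bearing alkyne carbon. That opposes the aryl and steric biases needed here, and it is also a Michael acceptor for carboxylates at high temperature.
- With the carbonyl carried as a silyl-protected carbinol, 17 is an ordinary aryl alkyl alkyne. For that class both remaining biases point to the 3-aryl-4-alkyl isomer.

**17 to 14, 15 and 8.**
- The pyridine ring is opened at N–C1', N–C3' and C4'–C4a'. This gives ammonia, propyne 15 and a bromobenzaldehyde.
- The C7'–alkyne bond is cut to iodide 13 and silyl ether 8, which is made from commercial alkynol 7.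
- Placing iodine and bromine on the same ring lets two Sonogashira couplings be run in the order of halide reactivity. A halide at C7' replaces the aldehyde homologation, acylation and asymmetric reduction sequence with one coupling of a chiral-pool alkyne.

**13 to 9.**
- The formyl C–C bond, the C–I bond and two O-alkyl bonds are cut back to 5-bromoresorcinol 9.
- Symmetry removes every positional question. Iodine enters between the two hydroxyls (10), after which the two open ring positions are equivalent for formylation (11). The aldehyde then differentiates the oxygens, since the chelated one (12) waits for methylation (13).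
- Halogenating a finished 6,8-dioxygenated isoquinoline would favour C5' instead.

**6 to 1.**
- The formyl C–C bond and the protecting groups are removed, back to methyl 2,4-dihydroxybenzoate 1.
- Blocking the 4-OH first (2) leaves a phenol whose only free ortho carbon is C3. A magnesium-mediated, strictly ortho formylation must therefore place the aldehyde between the two oxygens (3).
- Methylation (4), acetalisation (5) and saponification complete 6.

## Roads not taken

**Alternative 1:**
- *Cut.* The acetal carbon is excised altogether (C1–C8a and both C1–O bonds).
- *Forward key step.* Open-chain hydroxy ketone A2 would exchange onto HC(OMe)3 to give a 2-methoxy-1,3-benzodioxane. Me3SiOTf would ionise it, and ring A would close on the dioxocarbenium ion to give A1.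
- *Merits.*
  - Three bonds and two rings form in one operation.
  - No redox adjustment is needed at C1.
  - The attacking carbon is ortho to OMe and para to a silyloxy group, so it is electronically well matched.
  - The endgame is clearly shorter than the one chosen here, and it avoids reduction of a tetrasubstituted alkene.
- *Weak points.*
  - A2 is an aldol adduct that already holds both stereocentres. It has to come from an asymmetric aldol of an arylacetone with a doubly ortho-substituted aldehyde.
  - A2 is then exposed as a free beta-hydroxy ketone to a silylating Lewis acid, which invites retro-aldol cleavage, enol silane formation and loss of C4.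
  - Ring A in A2 has two activated positions ortho to the side chain, and only the bulk of the silyl group separates them.
  - A1 still lacks the formyl group, so the unfavourable late formylation returns.
- *Comparison.* The chosen plan offers a single possible C–H site, a masked ketone throughout, and a formyl carbon installed where its position is forced.

**Alternative 2:**
- *Cut.* The C3–C4 and O2–C1 bonds.
- *Forward key step.* The enol of homophthalic anhydride A4 would add to aldehyde A5 under a bifunctional squaramide, and the alkoxide would then acylate to give acid A3.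
- *Merits.*
  - Ring B and both carbon stereocentres arise in one catalytic asymmetric step from two simple partners.
  - In this respect it is better than the chosen plan, whose key step creates no stereocentre.
- *Weak points.*
  - A3 must be the cis acid, yet C4 is flanked by an aryl group and a carboxyl group. Under a basic catalyst it can drift to the trans isomer.
  - The carbonyl of A5 is shielded by two ortho alkoxy groups.
  - Turning CO2H into COCH3 takes further steps with organometallic reagents, in the presence of a lactone and at an epimerisable centre.
  - The formyl group is again missing.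
- *Comparison.* The chosen plan offers a cis relation that follows from the mechanism of hydrogen delivery, and a side chain that already has its two carbons.

**Alternative 3:**
- *Cut.* The carbocycle of the isoquinoline is taken apart (C8'–C7', C6'–C5', C8'–C8a').
- *Forward key step.* Photochemical Wolff rearrangement of diazoketone A7 would give a pyridylketene. This would add to siloxyalkyne A8, and the derived dienylketene would close onto the pyridine to give A6.
- *Merits.*
  - The hindered C3–C7' bond is never made by coupling.
  - The two ring oxygens emerge already differentiated, one as free OH and one as a silyl ether. This is neater than the four-step differentiation used here.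
- *Weak points.*
  - The electrocyclisation can close onto either carbon flanking C4 of the pyridine, and only one closure gives the 3-methylisoquinoline.
  - A8 already contains C3, C4 and ring B, so this road does not address the stereochemical problem. It needs its own route to an enantiopure isochroman bearing a sensitive ynol ether.
  - The sequence runs through irradiation and heating with an acetal and a ketal on board.
- *Comparison.* It is a way of making the isoquinoline, not the bicycle. The chosen plan makes the isoquinoline by robust cross-coupling and spends its key step on ring B.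

Key step: step 13

**Remarks on the chemistry**
- Compound 24 is carried as a mixture of C1 epimers, which converge in step 17.
- Slow rotation about the C3–C7' axis in 18 and 19 may show up as rotamers, which converge in step 15.
- The facial sense of step 15 is assigned from the allylic-strain model. The enantiomer of 7 is equally available should the sense prove opposite.

## Route

Step 1
Reactants: 1 methyl 2,4-dihydroxybenzoate
Product: 2 methyl 2-hydroxy-4-(methoxymethoxy)benzoate
Conditions: MOMCl (1.05 equiv), i-Pr2NEt, CH2Cl2, 0 °C to rt
Reagents that add atoms: chloromethyl methyl ether, COCCl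
Why: O-alkylation of a phenol; the 2-OH is locked in a hydrogen bond to the ester carbonyl, so one equivalent of reagent should alkylate only the free 4-OH, as is usual for 2,4-dihydroxyaryl carbonyl compounds.

Step 2
Reactants: 2 methyl 2-hydroxy-4-(methoxymethoxy)benzoate
Product: 3 methyl 3-formyl-2-hydroxy-4-(methoxymethoxy)benzoate
Conditions: MgCl2, Et3N, (CH2O)n, MeCN, reflux; cold 1 M HCl
Reagents that add atoms: paraformaldehyde (as formaldehyde), C=O
Why: Casnati–Skattebøl ortho-formylation, in which the magnesium phenoxide hands formaldehyde to an ortho carbon through a cyclic transition state and a second formaldehyde takes up hydride. The only free ortho carbon of 2 is C3, which is meta to the ester and ortho to both oxygens, so the aldehyde is forced into the gap between them.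

Step 3
Reactants: 3 methyl 3-formyl-2-hydroxy-4-(methoxymethoxy)benzoate
Product: 4 methyl 3-formyl-2-methoxy-4-(methoxymethoxy)benzoate
Conditions: MeI, K2CO3, DMF, rt to 40 °C
Reagents that add atoms: iodomethane, CI
Why: Williamson methylation of the remaining, doubly chelated phenol, which needs a polar solvent but has no competitor.

Step 4
Reactants: 4 methyl 3-formyl-2-methoxy-4-(methoxymethoxy)benzoate
Product: 5 methyl 3-(1,3-dioxan-2-yl)-2-methoxy-4-(methoxymethoxy)benzoate
Conditions: Me3SiO(CH2)3OSiMe3, Me3SiOTf (cat.), CH2Cl2, −78 to −20 °C; pyridine quench
Reagents that add atoms: 1,3-bis(trimethylsilyloxy)propane, C[Si](C)(C)OCCCO[Si](C)(C)C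
Why: Aprotic acetalisation with a bis-silyl ether, driven by formation of (Me3Si)2O, works on hindered electron-rich aldehydes at low temperature and should spare the methoxymethyl ether. The six-membered acetal of an aldehyde is the slower one to hydrolyse, which is wanted in step 13.

Step 5
Reactants: 5 methyl 3-(1,3-dioxan-2-yl)-2-methoxy-4-(methoxymethoxy)benzoate
Product: 6 3-(1,3-dioxan-2-yl)-2-methoxy-4-(methoxymethoxy)benzoic acid
Conditions: LiOH, THF–MeOH–H2O, 40 °C; 10% aq. citric acid to pH 4, 0 °C
Reagents that add atoms: lithium hydroxide, [Li+].[OH-]
Why: Saponification of a mono-ortho-substituted benzoate; both acetal-type groups are base-stable and a cold, weakly acidic work-up should keep them in place.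

Step 6
Reactants: 7 (R)-but-3-yn-2-ol
Product: 8 (R)-(but-3-yn-2-yloxy)(tert-butyl)dimethylsilane
Conditions: t-BuMe2SiCl, imidazole, CH2Cl2, 0 °C to rt
Reagents that add atoms: tert-butyldimethylsilyl chloride, CC(C)(C)[Si](C)(C)Cl
Why: Standard silylation with no bond to the stereocentre broken. The ether blocks dehydrogenation, and thus racemisation, of the carbinol by rhodium and copper in step 13.

Step 7
Reactants: 9 5-bromobenzene-1,3-diol
Product: 10 5-bromo-2-iodobenzene-1,3-diol
Conditions: I2 (1.0 equiv), NaHCO3, H2O, 0 °C to rt
Reagents that add atoms: iodine, II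
Why: Iodination of resorcinols with I2 in aqueous hydrogencarbonate goes to the carbon between the two hydroxyls. Here the other two positions are also flanked by bromine, and the product keeps its mirror symmetry.

Step 8
Reactants: 10 5-bromo-2-iodobenzene-1,3-diol
Product: 11 6-bromo-2,4-dihydroxy-3-iodobenzaldehyde
Conditions: MgCl2, Et3N, (CH2O)n, MeCN, reflux; cold 1 M HCl
Reagents that add atoms: paraformaldehyde (as formaldehyde), C=O
Why: Casnati–Skattebøl ortho-formylation. The two open ring positions of 10 are equivalent, so only one monoaldehyde can form, and the basic medium avoids the acid-induced migration of iodine known for 2-iodoresorcinols.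

Step 9
Reactants: 11 6-bromo-2,4-dihydroxy-3-iodobenzaldehyde
Product: 12 6-bromo-2-hydroxy-3-iodo-4-(methoxymethoxy)benzaldehyde
Conditions: MOMCl (1.05 equiv), i-Pr2NEt, CH2Cl2, 0 °C
Reagents that add atoms: chloromethyl methyl ether, COCCl
Why: Selective O-alkylation of the hydroxyl para to the formyl group. The ortho hydroxyl is hydrogen-bonded to the aldehyde and flanked on both sides, so it stays free.

Step 10
Reactants: 12 6-bromo-2-hydroxy-3-iodo-4-(methoxymethoxy)benzaldehyde
Product: 13 6-bromo-3-iodo-2-methoxy-4-(methoxymethoxy)benzaldehyde
Conditions: MeI, K2CO3, DMF, rt to 40 °C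
Reagents that add atoms: iodomethane, CI
Why: Williamson methylation of the chelated phenol; this fixes the future 8'-OMe and 6'-O pattern without any selective demethylation.

Step 11
Reactants: 13 6-bromo-3-iodo-2-methoxy-4-(methoxymethoxy)benzaldehyde; 8 (R)-(but-3-yn-2-yloxy)(tert-butyl)dimethylsilane
Product: 14 6-bromo-3-[(3R)-3-(tert-butyldimethylsilyloxy)but-1-yn-1-yl]-2-methoxy-4-(methoxymethoxy)benzaldehyde
Conditions: PdCl2(PPh3)2 (5 mol%), CuI (10 mol%), Et3N–THF, rt to 40 °C
Reagents that add atoms: none
Why: Sonogashira coupling. Oxidative addition of zerovalent palladium to C–I is much faster than to C–Br, so near room temperature only the iodide should react although it is the more hindered site. Both flanking oxygens are protected, so no benzofuran can form.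

Step 12
Reactants: 14 6-bromo-3-[(3R)-3-(tert-butyldimethylsilyloxy)but-1-yn-1-yl]-2-methoxy-4-(methoxymethoxy)benzaldehyde; 15 propyne
Product: 17 7-[(3R)-3-(tert-butyldimethylsilyloxy)but-1-yn-1-yl]-8-methoxy-6-(methoxymethoxy)-3-methylisoquinoline, via dialkynyl benzaldehyde 16 (not isolated)
Conditions: propyne (solution in DMF), PdCl2(PPh3)2, CuI, Et3N, DMF, 65 °C, sealed tube; then NH3 (7 M in MeOH), 85 °C
Reagents that add atoms: ammonia, N
Why: A second Sonogashira coupling at the bromide activated by the ortho formyl group, followed in the same flask by imine formation and copper-assisted 6-endo-dig attack of nitrogen on the propynyl group, the standard coupling–imination–annulation route to 3-substituted isoquinolines. Only the propynyl group is ortho to the imine, so the other alkyne is a spectator.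

Step 13
Reactants: 6 3-(1,3-dioxan-2-yl)-2-methoxy-4-(methoxymethoxy)benzoic acid; 17 7-[(3R)-3-(tert-butyldimethylsilyloxy)but-1-yn-1-yl]-8-methoxy-6-(methoxymethoxy)-3-methylisoquinoline
Product: 18 4-[(1R)-1-(tert-butyldimethylsilyloxy)ethyl]-7-(1,3-dioxan-2-yl)-8-methoxy-6-(methoxymethoxy)-3-[8-methoxy-6-(methoxymethoxy)-3-methylisoquinolin-7-yl]-1H-isochromen-1-one
Conditions: [Cp*RhCl2]2 (5 mol%), anhydrous Cu(OAc)2 (3 equiv), 4 Å molecular sieves, DMF, 100 °C, N2
Reagents that add atoms: none
Why: The carboxylate of 6 binds trivalent rhodium, and acetate-assisted concerted metalation–deprotonation can take place only at C6–H of the acid, because the other ortho carbon bears OMe; this gives a five-membered rhodacycle. Alkyne 17 then inserts into the Rh–aryl bond to give a seven-membered rhodacycle, and C–O reductive elimination at the metal closes ring B as a six-membered enol lactone in a formal [4+2] oxidative annulation that forms C4–C4a and O2–C3. Two Cu(OAc)2 return monovalent rhodium to the trivalent state. The closest known reaction type is the oxidative annulation of benzoic acids with aryl alkyl alkynes, which gives 3-aryl-4-alkylisocoumarins. The selectivity needed is that ring A bonds to the carbinol-bearing carbon, and two features of 17 secure it: an aryl group prefers the carbon that stays on the metal, and the bulky 2,6-disubstituted aryl avoids the short forming C–C bond. No stereocentre is created, and the silyl-protected carbinol centre is not touched. The third equivalent of Cu(OAc)2 is there to occupy the isoquinoline nitrogen, and dry conditions leave the acetal groups nothing to hydrolyse with.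

Step 14
Reactants: 18 4-[(1R)-1-(tert-butyldimethylsilyloxy)ethyl]-7-(1,3-dioxan-2-yl)-8-methoxy-6-(methoxymethoxy)-3-[8-methoxy-6-(methoxymethoxy)-3-methylisoquinolin-7-yl]-1H-isochromen-1-one
Product: 19 7-(1,3-dioxan-2-yl)-4-[(1R)-1-hydroxyethyl]-8-methoxy-6-(methoxymethoxy)-3-[8-methoxy-6-(methoxymethoxy)-3-methylisoquinolin-7-yl]-1H-isochromen-1-one
Conditions: n-Bu4NF, AcOH (1:1), THF, 0 °C to rt
Reagents that add atoms: none
Why: Fluoride desilylation, buffered so that the enol lactone is not opened by basic fluoride. The hydroxyl cannot migrate onto the lactone carbonyl because that would need a bridgehead alkene.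

Step 15
Reactants: 19 7-(1,3-dioxan-2-yl)-4-[(1R)-1-hydroxyethyl]-8-methoxy-6-(methoxymethoxy)-3-[8-methoxy-6-(methoxymethoxy)-3-methylisoquinolin-7-yl]-1H-isochromen-1-one
Product: 22 (3R,4R)-7-(1,3-dioxan-2-yl)-4-[(1R)-1-hydroxyethyl]-8-methoxy-6-(methoxymethoxy)-3-[8-methoxy-6-(methoxymethoxy)-3-methylisoquinolin-7-yl]-3,4-dihydro-1H-isochromen-1-one, via isoquinolinium tetrafluoroborate of the allylic alcohol 20 (not isolated), via isoquinolinium tetrafluoroborate of the dihydroisocoumarin 21 (not isolated)
Conditions: HBF4·OEt2 (1.0 equiv), CH2Cl2, 0 °C; [Ir(cod)(PCy3)(py)]PF6 (10 mol%), H2 (50 bar), CH2Cl2, rt; aq. NaHCO3 wash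
Reagents that add atoms: none
Why: Hydroxyl-directed homogeneous hydrogenation, the standard way to saturate tetrasubstituted alkenes from one face; protonation keeps the nitrogen off the cationic iridium. Allylic strain turns the carbinol C–H towards the C3 aryl group, so OH and CH3 lie on opposite faces, and the metal bound to the (R)-hydroxyl delivers both hydrogens to the face that gives 3R,4R. Syn addition makes the isoquinolinyl group and the side chain cis.

Step 16
Reactants: 22 (3R,4R)-7-(1,3-dioxan-2-yl)-4-[(1R)-1-hydroxyethyl]-8-methoxy-6-(methoxymethoxy)-3-[8-methoxy-6-(methoxymethoxy)-3-methylisoquinolin-7-yl]-3,4-dihydro-1H-isochromen-1-one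
Product: 24 (3R,4R)-4-[(1R)-1-acetoxyethyl]-7-(1,3-dioxan-2-yl)-8-methoxy-6-(methoxymethoxy)-3-[8-methoxy-6-(methoxymethoxy)-3-methylisoquinolin-7-yl]-3,4-dihydro-1H-isochromen-1-yl acetate (C1 epimers), via bis(diisobutylaluminium) lactolate 23 (not isolated)
Conditions: i-Bu2AlH (4 equiv), CH2Cl2, −78 °C; then pyridine, DMAP, Ac2O, −78 to 0 °C; aq. Rochelle salt
Reagents that add atoms: acetic anhydride, CC(=O)OC(C)=O
Why: Reductive acetylation of a lactone. The aluminium hemiacetal is stable at −78 °C and is acylated before it can open, so the C3–O2–C1 connectivity is kept, and the side-chain alkoxide is capped in the same flask with a small, acid-stable group. The C6' oxygen is still protected, so no quinone methide can form from the benzylic lactone.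

Step 17
Reactants: 24 (3R,4R)-4-[(1R)-1-acetoxyethyl]-7-(1,3-dioxan-2-yl)-8-methoxy-6-(methoxymethoxy)-3-[8-methoxy-6-(methoxymethoxy)-3-methylisoquinolin-7-yl]-3,4-dihydro-1H-isochromen-1-yl acetate (C1 epimers)
Product: 25 bridged acetal acetate (1R,3R,4R; side chain 1R): 7-formyl-6-hydroxy-8-methoxyisochroman with C1 bonded to O6' and C3 to C7' of 8'-methoxy-3'-methylisoquinoline and a 1-acetoxyethyl group on C4 cis to the isoquinoline
Conditions: TFA–CH2Cl2–H2O (20:78:2), 0 °C to rt; toluene azeotrope; aq. NaHCO3
Reagents that add atoms: water, O
Why: Acid removes both aryl methoxymethyl ethers and the dioxane, ionises the anomeric acetate to an oxocarbenium ion stabilised by the 8-OMe and 6-O donors, and the C6' phenol closes ring C by intramolecular acetalisation. C1 becomes R because the tethered phenol can reach only the face of ring B on which the isoquinoline stands. The protonated isoquinolinium disfavours ionisation at C3, and C4 has no adjacent carbonyl, so neither earlier centre should move.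

Step 18
Reactants: 25 bridged acetal acetate
Product: 26 bridged acetal alcohol (1R,3R,4R; side chain 1R): as 25 with a 1-hydroxyethyl group on C4
Conditions: K2CO3, MeOH, 0 °C to rt; aq. NH4Cl
Reagents that add atoms: none
Why: Zemplén-type methanolysis of the acetate. The acetal is base-stable, no enolisable centre exists yet, and the phenoxide is delocalised into the ortho formyl group, which should keep it from pushing out the aryloxy group at C1.

Step 19
Reactants: 26 bridged acetal alcohol
Product: 27 CNP0584953.1 (1R,3R,4S)
Conditions: Dess–Martin periodinane, NaHCO3, CH2Cl2, 0 °C to rt; short neutral work-up, deactivated silica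
Reagents that add atoms: none
Why: Dess–Martin oxidation converts hindered secondary alcohols under close to neutral conditions and tolerates phenols that are hydrogen-bonded to an ortho carbonyl group. The auxiliary carbinol centre is erased, and C4, untouched in space, changes its descriptor to S only because the priorities change. Placing this step last gives the labile beta-alkoxy alpha-aryl ketone no further acid or base to meet.

## Compound list

1 | methyl 2,4-dihydroxybenzoate | COC(=O)c1ccc(O)cc1O | starting material
2 | methyl 2-hydroxy-4-(methoxymethoxy)benzoate | COCOc1ccc(C(=O)OC)c(O)c1 | intermediate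
3 | methyl 3-formyl-2-hydroxy-4-(methoxymethoxy)benzoate | COCOc1ccc(C(=O)OC)c(O)c1C=O | intermediate
4 | methyl 3-formyl-2-methoxy-4-(methoxymethoxy)benzoate | COCOc1ccc(C(=O)OC)c(OC)c1C=O | intermediate
5 | methyl 3-(1,3-dioxan-2-yl)-2-methoxy-4-(methoxymethoxy)benzoate | COCOc1ccc(C(=O)OC)c(OC)c1C1OCCCO1 | intermediate
6 | 3-(1,3-dioxan-2-yl)-2-methoxy-4-(methoxymethoxy)benzoic acid | COCOc1ccc(C(=O)O)c(OC)c1C1OCCCO1 | intermediate
7 | (R)-but-3-yn-2-ol | C#C[C@@H](C)O | starting material
8 | (R)-(but-3-yn-2-yloxy)(tert-butyl)dimethylsilane | C#C[C@@H](C)O[Si](C)(C)C(C)(C)C | intermediate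
9 | 5-bromobenzene-1,3-diol | Oc1cc(O)cc(Br)c1 | starting material
10 | 5-bromo-2-iodobenzene-1,3-diol | Oc1cc(Br)cc(O)c1I | intermediate
11 | 6-bromo-2,4-dihydroxy-3-iodobenzaldehyde | O=Cc1c(Br)cc(O)c(I)c1O | intermediate
12 | 6-bromo-2-hydroxy-3-iodo-4-(methoxymethoxy)benzaldehyde | O=Cc1c(Br)cc(OCOC)c(I)c1O | intermediate
13 | 6-bromo-3-iodo-2-methoxy-4-(methoxymethoxy)benzaldehyde | O=Cc1c(Br)cc(OCOC)c(I)c1OC | intermediate
14 | 6-bromo-3-[(3R)-3-(tert-butyldimethylsilyloxy)but-1-yn-1-yl]-2-methoxy-4-(methoxymethoxy)benzaldehyde | O=Cc1c(Br)cc(OCOC)c(C#C[C@@H](C)O[Si](C)(C)C(C)(C)C)c1OC | intermediate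
15 | propyne | CC#C | starting material
16 | 3-[(3R)-3-(tert-butyldimethylsilyloxy)but-1-yn-1-yl]-2-methoxy-4-(methoxymethoxy)-6-(prop-1-yn-1-yl)benzaldehyde | O=Cc1c(C#CC)cc(OCOC)c(C#C[C@@H](C)O[Si](C)(C)C(C)(C)C)c1OC | intermediate
17 | 7-[(3R)-3-(tert-butyldimethylsilyloxy)but-1-yn-1-yl]-8-methoxy-6-(methoxymethoxy)-3-methylisoquinoline | COCOc1cc2cc(C)ncc2c(OC)c1C#C[C@@H](C)O[Si](C)(C)C(C)(C)C | intermediate
18 | 4-[(1R)-1-(tert-butyldimethylsilyloxy)ethyl]-7-(1,3-dioxan-2-yl)-8-methoxy-6-(methoxymethoxy)-3-[8-methoxy-6-(methoxymethoxy)-3-methylisoquinolin-7-yl]-1H-isochromen-1-one | COCOc1cc2c(c(OC)c1C1OCCCO1)C(=O)OC(c1c(OCOC)cc3cc(C)ncc3c1OC)=C2[C@@H](C)O[Si](C)(C)C(C)(C)C | intermediate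
19 | 7-(1,3-dioxan-2-yl)-4-[(1R)-1-hydroxyethyl]-8-methoxy-6-(methoxymethoxy)-3-[8-methoxy-6-(methoxymethoxy)-3-methylisoquinolin-7-yl]-1H-isochromen-1-one | COCOc1cc2c(c(OC)c1C1OCCCO1)C(=O)OC(c1c(OCOC)cc3cc(C)ncc3c1OC)=C2[C@@H](C)O | intermediate
20 | isoquinolinium tetrafluoroborate of 19 | COCOc1cc2c(c(OC)c1C1OCCCO1)C(=O)OC(c1c(OCOC)cc3cc(C)[nH+]cc3c1OC)=C2[C@@H](C)O.F[B-](F)(F)F | intermediate
21 | isoquinolinium tetrafluoroborate of 22 | COCOc1cc2c(c(OC)c1C1OCCCO1)C(=O)O[C@@H](c1c(OCOC)cc3cc(C)[nH+]cc3c1OC)[C@H]2[C@@H](C)O.F[B-](F)(F)F | intermediate
22 | (3R,4R)-7-(1,3-dioxan-2-yl)-4-[(1R)-1-hydroxyethyl]-8-methoxy-6-(methoxymethoxy)-3-[8-methoxy-6-(methoxymethoxy)-3-methylisoquinolin-7-yl]-3,4-dihydro-1H-isochromen-1-one (3,4-cis) | COCOc1cc2c(c(OC)c1C1OCCCO1)C(=O)O[C@@H](c1c(OCOC)cc3cc(C)ncc3c1OC)[C@H]2[C@@H](C)O | intermediate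
23 | bis(diisobutylaluminium) derivative of the lactol of 22 (C1 unassigned) | COCOc1cc2c(c(OC)c1C1OCCCO1)C(O[Al](CC(C)C)CC(C)C)O[C@@H](c1c(OCOC)cc3cc(C)ncc3c1OC)[C@H]2[C@@H](C)O[Al](CC(C)C)CC(C)C | intermediate
24 | (3R,4R)-4-[(1R)-1-acetoxyethyl]-7-(1,3-dioxan-2-yl)-8-methoxy-6-(methoxymethoxy)-3-[8-methoxy-6-(methoxymethoxy)-3-methylisoquinolin-7-yl]-3,4-dihydro-1H-isochromen-1-yl acetate (C1 epimers) | COCOc1cc2c(c(OC)c1C1OCCCO1)C(OC(C)=O)O[C@@H](c1c(OCOC)cc3cc(C)ncc3c1OC)[C@H]2[C@@H](C)OC(C)=O | intermediate
25 | bridged acetal acetate (1R,3R,4R; side chain 1R) | COc1c(C=O)c(O)cc2c1[C@H]1Oc3cc4cc(C)ncc4c(OC)c3[C@H](O1)[C@H]2[C@@H](C)OC(C)=O | intermediate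
26 | bridged acetal alcohol (1R,3R,4R; side chain 1R) | COc1c(C=O)c(O)cc2c1[C@H]1Oc3cc4cc(C)ncc4c(OC)c3[C@H](O1)[C@H]2[C@@H](C)O | intermediate
27 | CNP0584953.1 (1R,3R,4S) | COc1c(C=O)c(O)cc2c1[C@H]1Oc3cc4cc(C)ncc4c(OC)c3[C@H](O1)[C@H]2C(C)=O | target

## Step count and least certain steps

Total step count: 19. Longest linear sequence: 13 steps (9 to 27, steps 7 to 19).

**Step 13 (key step).**
- *Risk.* The most likely failure is slow insertion. The alkyne carries a 2,6-disubstituted aryl group on one end and a branched silyloxyalkyl group on the other, and the isoquinoline nitrogen competes for rhodium.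
  - A stalled cycle leaves time for protodecarboxylation of the electron-rich ortho-methoxy acid.
  - It also leaves time for acid-induced loss of the acetal or methoxymethyl groups, and for cyclisation of a freed phenol onto the alkyne.
  - Erosion of regioselectivity is possible if the two alkyne substituents turn out to be of similar effective size.
- *Fallback.* This keeps the same two bonds but replaces C–H activation by a halide.
  - It sets out from ester 5, which is borylated ortho to the ester with B2pin2, [Ir(OMe)(cod)]2 and P[3,5-(CF3)2C6H3]3 to give boronate F1.
  - Copper-mediated iododeboronation (CuI, phenanthroline, KI, air) gives iodide F2.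
  - A Larock-type annulation of F2 with 17 (Pd(OAc)2, Na2CO3, LiCl, DMF, 100 °C) places the bulkier group next to oxygen and comes back to the route at 18.

**Step 15.**
- *Risk.* The most likely failure is lack of turnover, because the metal must reach an alkene flanked by a perpendicular aryl ring with substituents on both faces.
  - Incomplete protonation of nitrogen would add catalyst poisoning.
  - Hydride insertion followed by beta-hydride elimination from the carbinol carbon would isomerise the allylic alcohol instead of saturating the alkene.
  - A change of the preferred rotamer about C4–C(carbinol) would weaken face selection.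
- *Fallback.* This changes from substrate direction to catalyst control.
  - It sets out from silyl ether 18.
  - 18 is hydrogenated with the catalyst prepared from [Ru(cod)(2-methylallyl)2], a chiral naphthylethyl-substituted imidazolinium tetrafluoroborate, KOt-Bu and enantiopure 1,2-diphenylethylenediamine. This type is known to reduce isocoumarins enantioselectively, and it would give silyl ether F3.
  - Because of the carbinol centre, any minor isomer is a separable diastereomer.
  - n-Bu4NF then returns the route to 22.

**Step 16.**
- *Risk.* The most likely failure is incomplete capture.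
  - The hindered side-chain alkoxide may acylate slowly.
  - The aluminium hemiacetal may open on warming, which allows over-reduction or re-closure on the wrong oxygen.
- *Fallback.* This separates protection from reduction and sets out from 22.
  - t-BuPh2SiCl and imidazole give silyl ether F4.
  - i-Bu2AlH at −78 °C gives lactol F5, which now has only one hydroxyl to close on.
  - The acid treatment of step 17 gives bridged silyl ether F6.
  - n-Bu4NF returns the route to 26.
  - The price is a bulkier group next to the 8'-OMe during ring closure.

**Step 17.**
- *Risk.* The most likely failure is incomplete closure. Ring B must flip so that the isoquinoline becomes axial and the side chain pseudo-equatorial, against H5 and the 8'-OMe, and in wet acid the equilibrium may rest at the lactol. Capture of liberated formaldehyde by the free phenols is a second risk.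
- *Fallback.* This splits deprotection from closure and sets out from 24.
  - HCl in MeOH at 0 °C, with aqueous work-up, gives methyl acetal F7, with both phenols and the aldehyde free.
  - PPTS in toluene at 80 °C over 5 Å molecular sieves then drives out methanol under anhydrous conditions and comes back at 25.

**Step 8.**
- *Risk.* The most likely failure is low reactivity, because the only open carbon lies between a magnesium phenoxide and bromine on a ring carrying two halogens. Long heating could cause loss of iodine.
- *Fallback.* This reverses the order and sets out from 9.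
  - Vilsmeier–Haack formylation (POCl3, DMF) gives aldehyde F8.
  - Iodination with I2 and NaHCO3 in water comes back at 11.
  - The price is that iodination then has two open sites, and relies on the preference of chelated 2,4-dihydroxyaryl carbonyl compounds for the carbon between the hydroxyls under basic conditions.

**Step 2.**
- *Risk.* The most likely failure is sluggish formylation, because the phenoxide is chelated by the ester and the target carbon is flanked on both sides.
- *Fallback.* This sets out from 1.
  - A Duff reaction (hexamethylenetetramine, TFA, reflux, then aqueous acid) goes to the carbon between the hydroxyls in chelated resorcinol carbonyl compounds and gives dihydroxy aldehyde F9.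
  - One equivalent of MOMCl with i-Pr2NEt then protects the less shielded 4-OH and comes back at 3.

## Further compounds

F1 | step 13 | methyl 3-(1,3-dioxan-2-yl)-2-methoxy-4-(methoxymethoxy)-6-(4,4,5,5-tetramethyl-1,3,2-dioxaborolan-2-yl)benzoate | COCOc1cc(B2OC(C)(C)C(C)(C)O2)c(C(=O)OC)c(OC)c1C1OCCCO1
F2 | step 13 | methyl 3-(1,3-dioxan-2-yl)-6-iodo-2-methoxy-4-(methoxymethoxy)benzoate | COCOc1cc(I)c(C(=O)OC)c(OC)c1C1OCCCO1
F3 | step 15 | tert-butyldimethylsilyl ether of 22 | COCOc1cc2c(c(OC)c1C1OCCCO1)C(=O)O[C@@H](c1c(OCOC)cc3cc(C)ncc3c1OC)[C@H]2[C@@H](C)O[Si](C)(C)C(C)(C)C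
F4 | step 16 | tert-butyldiphenylsilyl ether of 22 | COCOc1cc2c(c(OC)c1C1OCCCO1)C(=O)O[C@@H](c1c(OCOC)cc3cc(C)ncc3c1OC)[C@H]2[C@@H](C)O[Si](c1ccccc1)(c1ccccc1)C(C)(C)C
F5 | step 16 | lactol of F4 (C1 epimers) | COCOc1cc2c(c(OC)c1C1OCCCO1)C(O)O[C@@H](c1c(OCOC)cc3cc(C)ncc3c1OC)[C@H]2[C@@H](C)O[Si](c1ccccc1)(c1ccccc1)C(C)(C)C
F6 | step 16 | tert-butyldiphenylsilyl ether of 26 | COc1c(C=O)c(O)cc2c1[C@H]1Oc3cc4cc(C)ncc4c(OC)c3[C@H](O1)[C@H]2[C@@H](C)O[Si](c1ccccc1)(c1ccccc1)C(C)(C)C
F7 | step 17 | (1R)-1-[(3R,4R)-7-formyl-6-hydroxy-3-(6-hydroxy-8-methoxy-3-methylisoquinolin-7-yl)-1,8-dimethoxy-3,4-dihydro-1H-isochromen-4-yl]ethyl acetate (C1 epimers) | COc1c(C=O)c(O)cc2c1C(OC)O[C@@H](c1c(O)cc3cc(C)ncc3c1OC)[C@H]2[C@@H](C)OC(C)=O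
F8 | step 8 | 2-bromo-4,6-dihydroxybenzaldehyde | O=Cc1c(Br)cc(O)cc1O
F9 | step 2 | methyl 3-formyl-2,4-dihydroxybenzoate | COC(=O)c1ccc(O)c(C=O)c1O
A1 | alternative 1 | bridged acetal with ring A triisopropylsilyl ether | COc1cc(O[Si](C(C)C)(C(C)C)C(C)C)cc2c1[C@H]1Oc3cc4cc(C)ncc4c(OC)c3[C@H](O1)[C@H]2C(C)=O
A2 | alternative 1 | 4-hydroxy-4-(6-hydroxy-8-methoxy-3-methylisoquinolin-7-yl)-3-[3-methoxy-5-(triisopropylsilyloxy)phenyl]butan-2-one | COc1cc(O[Si](C(C)C)(C(C)C)C(C)C)cc(c1)[C@H](C(C)=O)[C@@H](O)c1c(O)cc2cc(C)ncc2c1OC
A3 | alternative 2 | cis-6-(benzyloxy)-8-methoxy-3-[8-methoxy-6-(methoxymethoxy)-3-methylisoquinolin-7-yl]-1-oxoisochromane-4-carboxylic acid | COc1cc(OCc5ccccc5)cc2c1C(=O)O[C@@H](c3c(OCOC)cc4cc(C)ncc4c3OC)[C@H]2C(=O)O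
A4 | alternative 2 | 6-(benzyloxy)-8-methoxyisochromane-1,3-dione | COc1cc(OCc2ccccc2)cc2c1C(=O)OC(=O)C2
A5 | alternative 2 | 8-methoxy-6-(methoxymethoxy)-3-methylisoquinoline-7-carbaldehyde | COCOc1cc2cc(C)ncc2c(OC)c1C=O
A6 | alternative 3 | 3-(8-hydroxy-3-methyl-6-triisopropylsilyloxyisoquinolin-7-yl)-1-methoxyisochroman with 4-(2-methyl-1,3-dioxolan-2-yl) group | COc1cc(OCc5ccccc5)cc2c1C(OC)O[C@@H](c1c(O[Si](C(C)C)(C(C)C)C(C)C)cc3cc(C)ncc3c1O)[C@H]2C1(C)OCCO1
A7 | alternative 3 | 2-diazo-1-(2-methylpyridin-4-yl)ethan-1-one | Cc1cc(ccn1)C(=O)C=[N+]=[N-]
A8 | alternative 3 | 3-[(triisopropylsilyloxy)ethynyl]-1-methoxyisochroman with 4-(2-methyl-1,3-dioxolan-2-yl) group | COc1cc(OCc5ccccc5)cc2c1C(OC)O[C@@H](C#CO[Si](C(C)C)(C(C)C)C(C)C)[C@H]2C1(C)OCCO1
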